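A charge of 5.0 µM of free enzyme has to turn over 0.050 M of starting material, and it is half the charge of the theta run, while self-condensation runs without enzyme.

| setting | theta | flask |
|---|---|---|
| starting material | 0.050 M | 0.050 M |
| second substrate | 0.060 M (fed, over 4.0 min) | 0.0600 M (fed, over 4.0 min) |
| free enzyme | 10 µM | 5.0 µM |
| remark | run made earlier; the fed solution adds 0.20 times the starting volume | the fed solution adds 0.20 times the starting volume |
| time |  | 4.0 h |

theta run (percent of the starting material charged)

| time / min | starting material / % | target / % |
|---|---|---|
| 4.00 | 87.0 | 8.5 |
| 8.00 | 72.2 | 19.8 |
| 20.0 | 41.1 | 46.9 |
| 50.0 | 7.1 | 78.5 |

(scatter of a reading: 0.5 percentage points)

- a species is counted by the starting material in it: one self-condensation product counts as two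
- charges are per starting volume, the dose included; the dosed solution carries all of it
- what was read earlier has a scatter of 0.5 percentage points, one standard deviation
- reactions considered so far: starting material + free enzyme <-> first complex; first complex <-> loaded enzyme + first product; second substrate + loaded enzyme <-> second complex; second complex -> free enzyme + target; 2 starting material -> self-condensation product
- the reaction counts as stopped when no species that holds the starting material changes by six tenths of a point or more over the second half of the time
- no earlier run changes the charge of free enzyme; that part of a forecast is a guess

- which holds at 4.0 h: what has brought the reaction to rest, or that it has not come to rest (it is still moving / all of the starting material has reacted / no working catalyst is left / the second substrate has run out first / forward and back rates have come level)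
- part of the starting material gone at 4.0 h
- the target standing at 4.0 h, as a percentage of the starting material charged
- amount of target if the flask were left three thousand times as long, in percent of the starting material charged

So this flask is a race, and I want its odds. In the theta run, what is neither starting material nor target is self-condensation product, apart from the enzyme-bound forms, which hold at most 0.0200% of the charge, and from 20.0 min to 50.0 min that gap gains 2.4 percentage points while target gains 32 points. But self-condensation goes with the square of c(starting material), and I take the enzyme route as going with its first power, so that ratio belongs to the mean starting material of the window, 24.1%. Dividing by this mean gives 0.315, which I call the competition number: the rate of self-condensation over the rate through the enzyme at the full charge of starting material, here a reading from the theta run that carries the scatter of 0.5 points in its percentages. It is a selectivity factor that falls in step with c(starting material), so the share ending as target is the natural log of one plus the number, divided by the number.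

But no earlier run changes c(free enzyme), so it is my guess that the number goes inversely with that charge. This flask then has 0.630, and I reckon 77.5% of target. Scaled the same way, the 50.0 min of the theta run become 100 min here, and the flask has longer than that, so I expect less starting material at its end than the 7.1% read at that point of the theta run.

The forecast gives 76% of target, 76.5% in the long run, 99.7% gone and "it is still moving", saying “Self-condensation takes a larger share”, and its target stands below my 77.5%.

The flask gives 78.6% of target with 100% of the starting material gone, and 78.6% of target in the long run.

    starting material + free enzyme ⇌ first complex (K = 280 M⁻¹, k = 2.20 × 10⁵ M⁻¹ min⁻¹)
    first complex ⇌ loaded enzyme + first product (K = 0.0320 M, k = 1700 min⁻¹)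
    second substrate + loaded enzyme ⇌ second complex (K = 9.10 M⁻¹, k = 56000 M⁻¹ s⁻¹)
    second complex → free enzyme + target (k = 680 min⁻¹)
    2 starting material → self-condensation product (k = 0.140 M⁻¹ min⁻¹)

The state of the flask at the end is this: all of the starting material has reacted; starting material is the limiting reagent, with less of it left, 0%, than the 35% of second substrate. With 8.5 × 10⁻⁶ M of free enzyme, the competition number drops from 0.630 to 0.371, which gives 85.1% of target; that neighbour flask stands at 84.6%.

The readings stem from a simulated flask for substances that don't exist; noise was put on by code.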